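(All runs were generated by integration with made-up constants; the scatter is artificial.)

Amounts first. The flask holds less substrate than reagent in the second phase, so substrate is the limiting reagent.

all flasks: substrate 10 mM
- zeta: reagent in the second phase 20 mM; run made earlier
- eta: reagent in the second phase 80 mM; run made earlier
- flask: reagent in the second phase 40.0 mM; time 40 h; volume of the second phase over the first 0.25

| zeta: time / h | zeta: target / % | eta: time / h | eta: target / % |
|---|---|---|---|
| 2.50 | 0 | 2.50 | 9 |
| 4.00 | 3 | 4.00 | 6 |
| 6.00 | 2 | 6.00 | 15 |
| 10.0 | 6 | 10.0 | 20 |
| 15.0 | 11 | 15.0 | 29 |
| 20.0 | 8 | 20.0 | 31 |
| 30.0 | 11 | 30.0 | 42 |

(each reading ± 2 percentage points)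

- in the second phase: reagent in the second phase; everything else is in the first
- charges count per volume of the first phase; a concentration in a rate is the amount of a species over the volume of its own phase; every rate counts per litre of the first phase
- the earlier runs were read with a standard deviation of 2 percentage points
- what may be going on: reagent in the reaction phase <-> reagent in the second phase; reagent in the reaction phase -> decomposed reagent; reagent in the reaction phase + target -> over-reacted product; substrate -> decomposition product; substrate + reagent in the reaction phase -> target; target <-> isomer of the product
- the earlier runs hold the two phases in the same ratio of volumes as the flask asked about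

1. target at 40 h, in percent of the substrate charged
2. the change that raises the amount of target at 40 h, in percent of the substrate charged most ("none" if none brings more than 2 percentage points) (Tuesday's / Thursday's / none)
3. amount of target at 40 h, in percent of the substrate charged, after Thursday's

*What is the balance of substrate?* It falls at a rate constant times [substrate] times [reagent in the reaction phase].

*And that second factor?* The second phase feeds it. Full conversion in the flask would take a quarter of the reagent charge. So I take [reagent in the reaction phase] as steady and proportional to the charge, which makes substrate pseudo-first-order.

*What do you carry?* The last eta reading gives 55.1 h: the decay time, in which substrate not yet turned into target falls by the factor e at the eta charge. I take it to go inversely with the charge, so I reckon 110 h for the flask. Target is then one minus the exponential of minus time over decay time.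

*Test it.* For the zeta run at 30.0 h it gives 12.7%, and the reading is 11%. The eta run at 20.0 h has the same charge times time as the flask, and it reads 31%.

*Commit.* The flask gets 30.5%. Tuesday's gets 51.6%.

*But is transfer slow?* The eta run reads 9% at 2.50 h, more than the decay time gives, so no lag shows. I leave Thursday's near 30.5%.

The forecast says 24%, from 20% to 28%, with 25% after Thursday's, from 20% to 33%, and picks Tuesday's. On the slowing it says “the likely cause is loss of reagent by decomposition”. I read the slowing as the fall of substrate itself, and there we differ.

The flask gives 33.3%, and 33.5% after Thursday's. The best change is Tuesday's, worth 18 percentage points.

    reagent in the reaction phase ⇌ reagent in the second phase, rate k1*([reagent in the reaction phase] - [reagent in the second phase]/K1) per volume of the first phase (partition coefficient = 47.0, kL = 9.00 × 10⁻⁴ s⁻¹)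
    reagent in the reaction phase → decomposed reagent (k = 2.70 × 10⁻⁶ s⁻¹)
    reagent in the reaction phase + target → over-reacted product (k = 2.20 × 10⁻⁴ M⁻¹ s⁻¹)
    substrate → decomposition product (k = 5.00 × 10⁻⁸ s⁻¹)
    substrate + reagent in the reaction phase → target (k = 0.00120 M⁻¹ s⁻¹)
    target ⇌ isomer of the product (K = 0.120, k = 4.20 × 10⁻⁵ s⁻¹)

At 40.0 h the flask's reagent in the second phase still stands at 80.3% of its own charge, while substrate stands at 60.5%. My 110 h was read from target, so it is not the flask's decay time of substrate: that 60.5% gives 79.6 h, which is shorter. Left until 3.0 d, the same flask holds 47.1% target and 5.62% isomer of the product, with 42% substrate where my 110 h gives 52.0%.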